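**Strategy**

The target is divided between C8 and C9 of its decane chain (C1 = CH2OAc, C10 on the oxane) into two C10 halves. The C9–C10 ethylene joining this bond to the quaternary, oxygen-bearing C2 of the oxane ring is the vinyl group of (R)-linalool after cyclisation. In one flask, 9-BBN places boron on the terminal vinyl carbon (the quaternary ring carbon enforces anti-Markovnikov addition) and a nickel-catalysed alkyl–alkyl Suzuki coupling joins it to (7R)-8-iodo-6,7-dihydrogeraniol, whose methyl centre stems from (S)-3-bromo-2-methylpropanol. Sharpless epoxidation, titanium-mediated epoxide-to-allylic-diol isomerisation and acetylation then create the 3-methylidene-1,2-diacetate head.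

Key step: step 6

Assumption: (R)-(−)-linalool (1) and (S)-(+)-3-bromo-2-methylpropan-1-ol (5) are used in their highest commercial optical purity, since the oxane centre and C7 of the target take their configuration directly from them. Locants C1–C10 in the text refer to the decane chain of the target.

**Route**

Step 1
Reactants: 1 (R)-(−)-linalool
Product: 3 (2R)-2-ethenyl-2,6,6-trimethyloxane, via organomercury acetate 2 (not isolated)
Conditions: Hg(OAc)2 (1.05 equiv), dry THF, 0 °C → rt; then 3 M NaOH, NaBH4, 0 °C
Reagents that add atoms: none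
Why: Intramolecular alkoxymercuration–demercuration: the tertiary hydroxyl attacks the mercurinium ion of the trisubstituted alkene at its tertiary carbon (Markovnikov, 6-endo) and NaBH4 replaces Hg by H; the C–O bond at the stereocentre is never broken, so the (R) configuration of linalool is retained.

Step 2
Reactants: 4 (4-bromobut-1-yn-1-yl)trimethylsilane; 5 (S)-(+)-3-bromo-2-methylpropan-1-ol
Product: 7 (2R)-2-methyl-7-(trimethylsilyl)hept-6-yn-1-ol, via Grignard reagent 6 (not isolated)
Conditions: 4, Mg, THF, rt; 5, MeMgBr (1.0 equiv), THF, −20 °C; then 6 (1.5 equiv), Li2CuCl4 (5 mol%), THF–NMP, −20 °C → rt; aq NH4Cl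
Reagents that add atoms: none
Why: Kochi-type copper-catalysed C(sp3)–C(sp3) coupling of a primary Grignard reagent with the primary bromide of the pre-formed magnesium alkoxide; the stereocentre of 5 is a spectator and its descriptor changes from S to R only through the change in CIP priorities.

Step 3
Reactants: 7 (2R)-2-methyl-7-(trimethylsilyl)hept-6-yn-1-ol
Product: 8 (2R)-2-methylhept-6-yn-1-ol
Conditions: K2CO3, MeOH, rt
Reagents that add atoms: none
Why: Methanolysis of the alkynyl C–Si bond under mild base should leave the alcohol and the stereocentre untouched.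

Step 4
Reactants: 8 (2R)-2-methylhept-6-yn-1-ol
Product: 9 (6R)-7-iodo-6-methylhept-1-yne
Conditions: I2, PPh3, imidazole, CH2Cl2, 0 °C → rt
Reagents that add atoms: iodine, II
Why: Appel-type iodination of the primary alcohol through its alkoxyphosphonium salt; the terminal alkyne and the β-stereocentre are not involved.

Step 5
Reactants: 9 (6R)-7-iodo-6-methylhept-1-yne
Product: 11 (2E,7R)-8-iodo-3,7-dimethyloct-2-en-1-ol, via alkenylalane 10 (not isolated)
Conditions: Me3Al (2.5 equiv), Cp2ZrCl2 (0.25 equiv), CH2Cl2, 0 °C → rt; then (CH2O)n, 0 °C → rt; aq Rochelle salt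
Reagents that add atoms: trimethylaluminium, C[Al](C)C; paraformaldehyde (as formaldehyde), C=O
Why: Negishi zirconium-catalysed carboalumination adds methyl and aluminium syn across the terminal alkyne with methyl on the internal carbon, and the (E)-alkenylalane is hydroxymethylated by formaldehyde with retention, which fixes the 2E geometry; the primary iodide is inert to these reagents.

Step 6
Reactants: 3 (2R)-2-ethenyl-2,6,6-trimethyloxane; 11 (2E,7R)-8-iodo-3,7-dimethyloct-2-en-1-ol
Product: 13 (2E,7R)-3,7-dimethyl-10-[(2S)-2,6,6-trimethyloxan-2-yl]dec-2-en-1-ol, via B-alkyl-9-BBN 12 (not isolated)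
Conditions: 3 (1.6 equiv), 9-BBN dimer (1.5 equiv B–H), THF, rt → 40 °C; then 11 (1.0 equiv), NiCl2·glyme (6 mol%), trans-N,N′-dimethylcyclohexane-1,2-diamine (8 mol%), KOt-Bu, i-BuOH, dioxane, rt
Reagents that add atoms: none
Why: 9-BBN adds syn and anti-Markovnikov to the vinyl group of 3 because the adjacent quaternary, oxygen-substituted C2 of the oxane ring blocks the internal carbon; boron therefore sits on the terminal carbon, three atoms from the ring oxygen, where neither β-alkoxy elimination nor chain walking is possible. After activation of 12 as its alkoxyborate (KOt-Bu/i-BuOH), the Ni–diamine catalyst abstracts iodine from 11 to give the primary C8 radical, which is captured at nickel and joined to the transmetalated alkyl group by C(sp3)–C(sp3) reductive elimination, forming C8–C9. The closest known reaction type is the one-pot hydroboration/nickel-catalysed alkyl–alkyl Suzuki–Miyaura coupling of B-alkyl-9-BBN reagents with unactivated alkyl halides. No ring is closed and no stereocentre is created: the C7 methyl centre is β to the reacting carbon and the oxane C2 centre is quaternary, so both should be carried through unchanged. The step needs chemoselectivity for the C–I bond over the free allylic hydroxyl and the trisubstituted alkene of 11; the first is secured because the protocol itself runs in the presence of an alcohol, the second because all B–H is consumed by the excess of 3 before 11 is added, and the radical-type halide activation is insensitive to the β-methyl branch.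

Step 7
Reactants: 13 (2E,7R)-3,7-dimethyl-10-[(2S)-2,6,6-trimethyloxan-2-yl]dec-2-en-1-ol
Product: 14 [(2S,3S)-3-methyl-3-{(4S)-4-methyl-7-[(2S)-2,6,6-trimethyloxan-2-yl]heptyl}oxiran-2-yl]methanol
Conditions: Ti(OiPr)4 (10 mol%), L-(+)-diethyl tartrate (12 mol%), t-BuOOH, 4 Å MS, CH2Cl2, −20 °C
Reagents that add atoms: tert-butyl hydroperoxide, CC(C)(C)OO
Why: Sharpless asymmetric epoxidation of the only alkene, an (E)-3,3-disubstituted allylic alcohol of the geraniol type; L-(+)-tartrate delivers oxygen to the face that gives the (2S,3S)-epoxide under reagent control (the former C7 centre is spatially unchanged; it is named 4S in the heptyl chain only through a CIP priority change).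

Step 8
Reactants: 14 [(2S,3S)-3-methyl-3-{(4S)-4-methyl-7-[(2S)-2,6,6-trimethyloxan-2-yl]heptyl}oxiran-2-yl]methanol
Product: 15 (2R,7R)-7-methyl-3-methylidene-10-[(2S)-2,6,6-trimethyloxan-2-yl]decane-1,2-diol
Conditions: Ti(OiPr)4 (2 equiv), CH2Cl2, rt → 40 °C; aq tartaric acid
Reagents that add atoms: none
Why: Sharpless titanium-mediated isomerisation of a 2,3-epoxy alcohol to an allylic 1,2-diol: the epoxide, bound to titanium through the C1 oxygen, opens at tertiary C3 and a titanium-bound isopropoxide removes a proton from the methyl group that is cis to the CH2O–Ti arm, which should give the exocyclic methylidene; the C2–O bond is kept, so the SAE-derived centre becomes 2R by priority change only.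

Step 9
Reactants: 15 (2R,7R)-7-methyl-3-methylidene-10-[(2S)-2,6,6-trimethyloxan-2-yl]decane-1,2-diol
Product: 16 (2R,7R)-7-methyl-3-methylidene-10-[(2S)-2,6,6-trimethyloxan-2-yl]decane-1,2-diyl diacetate
Conditions: Ac2O, pyridine, DMAP (cat.), CH2Cl2, 0 °C → rt
Reagents that add atoms: acetic anhydride, CC(=O)OC(C)=O
Why: DMAP-catalysed acylation of the primary and the secondary allylic hydroxyl should proceed without touching any stereocentre.

**Compound list**

1 | (R)-(−)-linalool, (3R)-3,7-dimethylocta-1,6-dien-3-ol | C=C[C@](C)(O)CCC=C(C)C | starting material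
2 | [(6R)-6-ethenyl-2,2,6-trimethyloxan-3-yl]mercury(II) acetate (C3 epimers) | C=C[C@@]1(C)CCC([Hg]OC(C)=O)C(C)(C)O1 | intermediate
3 | (2R)-2-ethenyl-2,6,6-trimethyloxane | C=C[C@@]1(C)CCCC(C)(C)O1 | intermediate
4 | (4-bromobut-1-yn-1-yl)trimethylsilane | C[Si](C)(C)C#CCCBr | starting material
5 | (S)-(+)-3-bromo-2-methylpropan-1-ol | C[C@@H](CO)CBr | starting material
6 | [4-(trimethylsilyl)but-3-yn-1-yl]magnesium bromide | C[Si](C)(C)C#CCC[Mg]Br | intermediate
7 | (2R)-2-methyl-7-(trimethylsilyl)hept-6-yn-1-ol | C[Si](C)(C)C#CCCC[C@@H](C)CO | intermediate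
8 | (2R)-2-methylhept-6-yn-1-ol | C#CCCC[C@@H](C)CO | intermediate
9 | (6R)-7-iodo-6-methylhept-1-yne | C#CCCC[C@@H](C)CI | intermediate
10 | [(1E,6R)-7-iodo-2,6-dimethylhept-1-en-1-yl]dimethylalane | C[Al](C)/C=C(\C)CCC[C@@H](C)CI | intermediate
11 | (2E,7R)-8-iodo-3,7-dimethyloct-2-en-1-ol | OC/C=C(\C)CCC[C@@H](C)CI | intermediate
12 | 9-{2-[(2S)-2,6,6-trimethyloxan-2-yl]ethyl}-9-borabicyclo[3.3.1]nonane | C[C@]1(CCB2C3CCCC2CCC3)CCCC(C)(C)O1 | intermediate
13 | (2E,7R)-3,7-dimethyl-10-[(2S)-2,6,6-trimethyloxan-2-yl]dec-2-en-1-ol | OC/C=C(\C)CCC[C@@H](C)CCC[C@@]1(C)CCCC(C)(C)O1 | intermediate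
14 | [(2S,3S)-3-methyl-3-{(4S)-4-methyl-7-[(2S)-2,6,6-trimethyloxan-2-yl]heptyl}oxiran-2-yl]methanol | C[C@@]1(CCC[C@@H](C)CCC[C@@]2(C)CCCC(C)(C)O2)O[C@H]1CO | intermediate
15 | (2R,7R)-7-methyl-3-methylidene-10-[(2S)-2,6,6-trimethyloxan-2-yl]decane-1,2-diol | C=C(CCC[C@@H](C)CCC[C@@]1(C)CCCC(C)(C)O1)[C@H](CO)O | intermediate
16 | (2R,7R)-7-methyl-3-methylidene-10-[(2S)-2,6,6-trimethyloxan-2-yl]decane-1,2-diyl diacetate | C=C(CCC[C@@H](C)CCC[C@@]1(C)CCCC(C)(C)O1)[C@H](COC(C)=O)OC(C)=O | target

**Step count**

Total steps: 9. Longest linear sequence: 8 steps (steps 2–9, from 4 and 5).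

**Steps most likely to fail**

Step 6. The C8 radical may be lost by 1,5-hydrogen transfer from the allylic C4–H or by reduction, the hindered borane may transmetalate slowly, or nickel may engage the allylic C–O bond. The fallback replaces the boron/nickel manifold by a copper-catalysed Grignard coupling. It sets out from 12, which is oxidised (NaOH, H2O2) to 2-[(2R)-2,6,6-trimethyloxan-2-yl]ethan-1-ol F1. CBr4/PPh3 should convert this into (2R)-2-(2-bromoethyl)-2,6,6-trimethyloxane F2, and magnesium in THF into {2-[(2R)-2,6,6-trimethyloxan-2-yl]ethyl}magnesium bromide F3. Iodide 11, deprotonated first with one equivalent of MeMgBr, is then coupled with F3 under Li2CuCl4 catalysis (THF, −20 °C → rt), a combination with broad precedent for β-methyl-branched primary iodides. The fallback comes back to the route at 13.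

Step 8. Regiocontrol of the proton removal may be lost, giving the endocyclic C3=C4 alkene, or isopropoxide may be transferred to C3. The fallback uses a silyl triflate-induced opening with base-mediated elimination instead of the titanium template. It sets out from 14, which is silylated (TBSCl, imidazole) to tert-butyl{[(2S,3S)-3-methyl-3-{(4S)-4-methyl-7-[(2S)-2,6,6-trimethyloxan-2-yl]heptyl}oxiran-2-yl]methoxy}dimethylsilane F4. TMSOTf/2,6-lutidine at −78 °C followed by DBU should open the epoxide at C3 and remove a proton preferentially from the less hindered methyl group, giving tert-butyl{[(2R,7R)-7-methyl-3-methylidene-10-[(2S)-2,6,6-trimethyloxan-2-yl]-2-(trimethylsilyloxy)decyl]oxy}dimethylsilane F5. TBAF removes both silyl groups, and the fallback comes back to the route at 15.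

Step 1. Closure may go to the five-membered ether, adventitious water may hydrate the alkene, or reductive demercuration may eliminate back to linalool. The fallback is a selenium-induced cyclisation followed by radical reduction. It sets out from 1, which with PhSeCl (CH2Cl2, −78 °C → rt, equilibrating conditions) should give the Markovnikov six-membered ether (6R)-6-ethenyl-2,2,6-trimethyl-3-(phenylselanyl)oxane F6. Bu3SnH/AIBN (toluene, 80 °C) cleaves the C–Se bond, and the fallback comes back to the route at 3.

**Further compounds**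

F1 | step 6 | 2-[(2R)-2,6,6-trimethyloxan-2-yl]ethan-1-ol | C[C@]1(CCO)CCCC(C)(C)O1
F2 | step 6 | (2R)-2-(2-bromoethyl)-2,6,6-trimethyloxane | C[C@]1(CCBr)CCCC(C)(C)O1
F3 | step 6 | {2-[(2R)-2,6,6-trimethyloxan-2-yl]ethyl}magnesium bromide | C[C@]1(CC[Mg]Br)CCCC(C)(C)O1
F4 | step 8 | tert-butyl{[(2S,3S)-3-methyl-3-{(4S)-4-methyl-7-[(2S)-2,6,6-trimethyloxan-2-yl]heptyl}oxiran-2-yl]methoxy}dimethylsilane | C[C@@]1(CCC[C@@H](C)CCC[C@@]2(C)CCCC(C)(C)O2)O[C@H]1CO[Si](C)(C)C(C)(C)C
F5 | step 8 | tert-butyl{[(2R,7R)-7-methyl-3-methylidene-10-[(2S)-2,6,6-trimethyloxan-2-yl]-2-(trimethylsilyloxy)decyl]oxy}dimethylsilane | C=C(CCC[C@@H](C)CCC[C@@]1(C)CCCC(C)(C)O1)[C@H](CO[Si](C)(C)C(C)(C)C)O[Si](C)(C)C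
F6 | step 1 | (6R)-6-ethenyl-2,2,6-trimethyl-3-(phenylselanyl)oxane | C=C[C@@]1(C)CCC([Se]c2ccccc2)C(C)(C)O1
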